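(Readings and results are simulated for substances that don't exist; scatter was added.)

Early on, the target readings climb in Friday's and Saturday's runs and then level off: Friday's run reads on average 14.7% from 6.00 h on, and the hotter Saturday's run 10.0% from 1.33 h on, each within the scatter of a reading.

| flask | substrate | first nucleophile | second nucleophile | protic impurity | temperature | remark | time |
|---|---|---|---|---|---|---|---|
| Friday's | 27 mM | 0.95 equiv | 1.5 equiv | 7.6 mM | 26 °C | run made earlier |  |
| Saturday's | 27 mM | 0.95 equiv | 1.5 equiv | 12 mM | 40 °C | run made earlier |  |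
| Sunday's | 27 mM | 1.9 equiv | 1.5 equiv | 5.4 mM | 26 °C | run made earlier |  |
| epsilon | 27 mM | 0.950 equiv | 1.50 equiv | 5.40 mM | 45 °C |  | 8.0 h |
| beta | 27 mM | 0.950 equiv | 1.50 equiv | 5.40 mM | 20 °C |  | 8.0 h |

| run | time / h | target / % | other capture product / % |
|---|---|---|---|
| Friday's | 1.00 | 7.3 | 0.5 |
| Friday's | 3.00 | 12.1 | 1.5 |
| Friday's | 6.00 | 15.2 | 1.6 |
| Friday's | 10.0 | 15.8 | 0.6 |
| Friday's | 12.0 | 14.1 | 2.8 |
| Friday's | 15.0 | 13.9 | 1.9 |
| Saturday's | 0.417 | 7.5 | 0.7 |
| Saturday's | 1.33 | 10.4 | 0.2 |
| Saturday's | 2.50 | 10.4 | 1.3 |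
| Saturday's | 4.00 | 8.8 | 0 |
| Saturday's | 5.00 | 11.0 | 1.5 |
| Saturday's | 6.00 | 9.6 | 0.7 |
| Sunday's | 1.33 | 15.9 | 0.8 |
| Sunday's | 2.50 | 20.8 | 0 |
| Sunday's | 5.00 | 24.4 | 2.2 |
| Sunday's | 8.00 | 24.3 | 2.3 |
| Sunday's | 15.0 | 25.2 | 2.7 |

(standard deviation of a reading: 1 percentage point)

1. which flask leads in share of target in all that became target or other capture product or solvolysis product ("all alike" within 1.5 percentage points) (epsilon / beta / all alike)
2. share of target in all that became target or other capture product or solvolysis product, epsilon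
3. share of target in all that became target or other capture product or solvolysis product, beta

- a reading or a percentage of target counts all its forms, free or not

For a quick number, take the substrate as gone on those plateaus, so that each plateau reading is the share s asked for. The useful form of s is its odds ω, the share of target over the share of everything else, a selectivity factor for the finished flask:

ω(Friday) = 0.173, ω(Saturday) = 0.112

g = ln(ω(Friday)/ω(Saturday)) / (temperature gap) = 0.0313 K⁻¹

This g, the temperature penalty, the fall of ln ω per kelvin, is read between the two runs and assumed constant from 20 °C to 45 °C. Saturday's run also carried 12 mM of protic impurity against 7.6 mM on Friday, and g carries that along. Stepping from the nearest run: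

epsilon, from Saturday's: ω = 0.0954, s = 8.71%

beta, from Friday's: ω = 0.209, s = 17.3%

So on this reckoning beta leads by 8.6 percentage points, more than the margin. These are shares of finished flasks, and beta runs colder than Friday's run for 8.0 h, so it may stand unfinished.

Your forecast also names beta, with 9% (6.5% to 13%) for epsilon and 18% (15% to 21%) for beta, holding that “a fast competing loss of substrate, presumably solvolysis, sets the yield”. The reckoning above stands below both centres.

The flasks give beta in the lead, with 8.33% in epsilon and 21.2% in beta.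

    substrate → intermediate (k = 5.33 × 10⁻⁵ s⁻¹, Ea = 89.0 kJ mol⁻¹)
    first nucleophile + protic impurity → quenched reagent (k = 0.00133 M⁻¹ s⁻¹, Ea = 74.0 kJ mol⁻¹)
    first nucleophile ⇌ dormant form (K = 23.5, k = 3.53 × 10⁻⁵ s⁻¹, Ea = 94.0 kJ mol⁻¹, ΔH = 51.0 kJ mol⁻¹)
    second nucleophile + intermediate → other capture product (k = 0.00109 M⁻¹ s⁻¹, Ea = 55.0 kJ mol⁻¹)
    first nucleophile + target ⇌ idle adduct, settled at all times (K = 120 M⁻¹, ΔH = −41.0 kJ mol⁻¹)
    intermediate → solvolysis product (k = 0.00134 s⁻¹, Ea = 89.0 kJ mol⁻¹)
    first nucleophile + intermediate → target (k = 0.0274 M⁻¹ s⁻¹, Ea = 58.0 kJ mol⁻¹)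
    (constants at 20 °C)

Epsilon, with 0% of its substrate left, reads 8.33% against 8.71% from g. Beta run at 35 °C, with 0.011% left, reads 11.4% against 11.5% from g. Beta itself still holds 22% of its substrate and reads above its figure from g. In beta, intermediate passes into solvolysis product 3.5 times as fast as into target at 2.60 h, and 8.9 times as fast at 8.00 h. Left until 80.0 h, beta reads 17.9%.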